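**Retrosynthetic overview** (cadinane numbering: C1/C6 ring fusion, C3 and C9 carbinols, C4=C5, C7=C11, C10–CH3, C12 = CH2O)
1. Target 16 ⇐ triol 14 (formate, then two acetates) ⇐ bromo diol 13 (Stille CH2OH for Br, retention) ⇐ bromo enedione 12 (Luche sets C3 and C9) ⇐ bromo ketone 10 (C3 allylic oxidation).
2. Ring B, formed second (the 1,10-type closure): ring-A allyl cation captured by a but-2-ynyl terminator, with bromide adding anti; this sets C6 (cis fusion) and the C7=C11 geometry.
3. Ring A, formed first (the 1,6-type closure): catalytic asymmetric carbonyl-ene of the neral-type (2Z)-enal 7; the carbinol C–H is the hydrogen transferred, so C1 is set and C9 emerges as a ketone.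
4. Both closures are run in one pot (7 → 8 → 10); C10 is then set by equilibration next to the C9 ketone.
5. 7 ⇐ neryl acetate 1 + 1-bromobut-2-yne 4 (SeO2 oxidation, Zn Barbier, deacetylation, TEMPO).

Assumption: the enantiomer of the confined IDPi acid used in step 5 is the one that gives the ring configuration drawn for 8; its sense is taken from the known neral → isopiperitenol cyclisation, and both catalyst enantiomers are available.

**Step 1**
Reactants: 1 neryl acetate [(2Z)-3,7-dimethylocta-2,6-dien-1-yl acetate]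
Product: 3 (2Z,6E)-3,7-dimethyl-8-oxoocta-2,6-dien-1-yl acetate, via 8-hydroxyneryl acetate 2 (not isolated)
Conditions: SeO2 (0.1 eq), salicylic acid (0.1 eq), t-BuOOH (3.5 eq), CH2Cl2, 23 °C; filter; then MnO2 (10 eq), CH2Cl2, 23 °C
Reagents that add atoms: tert-butyl hydroperoxide CC(C)(C)OO (oxygen relayed by catalytic SeO2)
Why: SeO2/t-BuOOH allylic oxidation (ene, then [2,3] shift) attacks only the electron-rich 6,7-alkene at its (E)-methyl group, the 2,3-alkene being deactivated by the allylic acetate, and MnO2 takes the allylic alcohol to the (6E)-enal without touching the (2Z)-alkene.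

**Step 2**
Reactants: 3 (2Z,6E)-3,7-dimethyl-8-oxoocta-2,6-dien-1-yl acetate; 4 1-bromobut-2-yne
Product: 5 (2Z,6E)-8-hydroxy-3,7-dimethyldodeca-2,6-dien-10-yn-1-yl acetate (racemic at C8)
Conditions: Zn dust (2 eq), 4 (1.5 eq), THF/sat. aq NH4Cl, 0 → 23 °C
Reagents that add atoms: none
Why: Zinc Barbier reaction in which the allenyl/propargyl zinc species adds 1,2 to the enal through an SE2' transition state to give the homopropargylic alcohol with an internal alkyne; the racemic carbinol is harmless because it becomes the C9 ketone in step 5.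

**Step 3**
Reactants: 5 (2Z,6E)-8-hydroxy-3,7-dimethyldodeca-2,6-dien-10-yn-1-yl acetate
Product: 6 (2Z,6E)-3,7-dimethyldodeca-2,6-dien-10-yne-1,8-diol (racemic at C8)
Conditions: K2CO3 (0.2 eq), MeOH, 23 °C
Reagents that add atoms: none
Why: Base-catalysed transesterification removes the primary acetate and leaves the alkenes, the alkyne and the secondary alcohol untouched.

**Step 4**
Reactants: 6 (2Z,6E)-3,7-dimethyldodeca-2,6-dien-10-yne-1,8-diol
Product: 7 (2Z,6E)-8-hydroxy-3,7-dimethyldodeca-2,6-dien-10-ynal (racemic at C8)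
Conditions: TEMPO (10 mol %), PhI(OAc)2 (1.1 eq), CH2Cl2, 0 → 23 °C
Reagents that add atoms: none
Why: TEMPO/PhI(OAc)2 oxidation is selective for the primary allylic alcohol over the secondary one and gives the neral-type (2Z)-enal without Z/E isomerisation.

**Step 5** (key step, one pot)
Reactants: 7 (2Z,6E)-8-hydroxy-3,7-dimethyldodeca-2,6-dien-10-ynal
Product: 10 (1R,4E,4aS,8aS)-4-(1-bromoethylidene)-1,6-dimethyl-3,4,4a,7,8,8a-hexahydronaphthalen-2(1H)-one (cis-fused), via hydroxy ketone 8 (not isolated), via 10-epi-bromo ketone 9 (not isolated)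
Conditions: chiral IDPi Brønsted acid (2 mol %), CHCl3, −30 °C; then CH2Cl2, SnBr4 (1.5 eq), −78 → −30 °C; then Et3N, MeOH, −30 → 23 °C
Reagents that add atoms: tin(IV) bromide Br[Sn](Br)(Br)Br
Why: Proposed new method: the confined chiral acid activates the (2Z)-enal for an intramolecular type-I carbonyl-ene reaction (closest known reaction: IDPi-catalysed cyclisation of neral to isopiperitenol) whose chair transition state transfers the hydrogen of the (E)-substituent of the 6,7-alkene, here the carbinol C–H, so ring A forms with catalyst-controlled C1 and the side chain emerges as the C9 ketone; SnBr4 then ionises the allylic alcohol to the cyclohexenyl cation, which the but-2-ynyl group captures by axial attack with an equatorial tether to give the cis fusion at C6, the linear vinyl cation takes bromide anti to the new C–C bond and from the less hindered C8 side (closest known reactions: Johnson alkyne-terminated cation–olefin cyclisation and halo-Prins alkyne cyclisation), and the amine quench equilibrates C10 to the equatorial-methyl epimer.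

**Step 6**
Reactants: 10 (1R,4E,4aS,8aS)-4-(1-bromoethylidene)-1,6-dimethyl-3,4,4a,7,8,8a-hexahydronaphthalen-2(1H)-one
Product: 12 (1R,4E,4aS,8aS)-4-(1-bromoethylidene)-1,6-dimethyl-3,4,4a,8a-tetrahydronaphthalene-2,7(1H,8H)-dione, via 3-hydroxy bromo ketone 11 (not isolated)
Conditions: SeO2 (0.5 eq), t-BuOOH (3 eq), CH2Cl2, 0 → 23 °C; work-up; then Dess–Martin periodinane (1.5 eq), NaHCO3, CH2Cl2, 0 °C
Reagents that add atoms: tert-butyl hydroperoxide CC(C)(C)OO (oxygen relayed by SeO2)
Why: SeO2 ene/[2,3] allylic oxidation follows the Sharpless–Rapoport rules (ring CH2 on the more substituted end of the only electron-rich alkene, the vinyl bromide being inert), and Dess–Martin oxidation converges both C3 epimers on the enone.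

**Step 7**
Reactants: 12 (1R,4E,4aS,8aS)-4-(1-bromoethylidene)-1,6-dimethyl-3,4,4a,8a-tetrahydronaphthalene-2,7(1H,8H)-dione
Product: 13 (1R,2R,4E,4aS,7R,8aS)-4-(1-bromoethylidene)-1,6-dimethyl-1,2,3,4,4a,7,8,8a-octahydronaphthalene-2,7-diol
Conditions: NaBH4 (3 eq), CeCl3·7H2O (2.2 eq), MeOH/CH2Cl2, −78 → −40 °C
Reagents that add atoms: none
Why: Luche reduction delivers hydride 1,2 to the enone and axially to the C9 ketone, in both cases from the convex face of the cis-fused bicycle (anti to the axial C1–C10 bond at C3, giving the equatorial alcohol at C9), which sets 3R and 9R.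

**Step 8**
Reactants: 13 (1R,2R,4E,4aS,7R,8aS)-4-(1-bromoethylidene)-1,6-dimethyl-1,2,3,4,4a,7,8,8a-octahydronaphthalene-2,7-diol
Product: 14 (1R,2R,4E,4aS,7R,8aS)-4-(1-hydroxypropan-2-ylidene)-1,6-dimethyl-1,2,3,4,4a,7,8,8a-octahydronaphthalene-2,7-diol
Conditions: Bu3SnCH2OH (1.5 eq), Pd2(dba)3 (5 mol %), P(2-furyl)3 (20 mol %), CuI (10 mol %), NMP, 80 °C
Reagents that add atoms: (tributylstannyl)methanol OC[Sn](CCCC)(CCCC)CCCC
Why: Stille coupling of the alkenyl bromide with the hydroxymethyl stannane proceeds with retention of alkene geometry, so the CH2OH ends up cis to C8 as in the target.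

**Step 9**
Reactants: 14 (1R,2R,4E,4aS,7R,8aS)-4-(1-hydroxypropan-2-ylidene)-1,6-dimethyl-1,2,3,4,4a,7,8,8a-octahydronaphthalene-2,7-diol
Product: 16 (1R,2R,4E,4aS,7R,8aS)-4-[1-(formyloxy)propan-2-ylidene]-1,6-dimethyl-1,2,3,4,4a,7,8,8a-octahydronaphthalene-2,7-diyl diacetate, via 12-O-formyl triol 15 (not isolated)
Conditions: acetic formic anhydride (1.2 eq), pyridine, CH2Cl2, −40 °C; then Ac2O (6 eq), DMAP (cat.), 0 → 23 °C
Reagents that add atoms: acetic formic anhydride CC(=O)OC=O; acetic anhydride CC(=O)OC(C)=O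
Why: The unhindered primary allylic alcohol is formylated chemoselectively by the much more reactive mixed anhydride at low temperature, and the two secondary alcohols are then acetylated under DMAP catalysis without disturbing the formate or any stereocentre.

**Compound list**
1 | neryl acetate, (2Z)-3,7-dimethylocta-2,6-dien-1-yl acetate | CC(=O)OC/C=C(/C)CCC=C(C)C | starting material
2 | (2Z,6E)-8-hydroxy-3,7-dimethylocta-2,6-dien-1-yl acetate | CC(=O)OC/C=C(/C)CC/C=C(\C)CO | intermediate
3 | (2Z,6E)-3,7-dimethyl-8-oxoocta-2,6-dien-1-yl acetate | CC(=O)OC/C=C(/C)CC/C=C(\C)C=O | intermediate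
4 | 1-bromobut-2-yne | CC#CCBr | starting material
5 | (2Z,6E)-8-hydroxy-3,7-dimethyldodeca-2,6-dien-10-yn-1-yl acetate (racemic) | CC(=O)OC/C=C(/C)CC/C=C(\C)C(O)CC#CC | intermediate
6 | (2Z,6E)-3,7-dimethyldodeca-2,6-dien-10-yne-1,8-diol (racemic) | OC/C=C(/C)CC/C=C(\C)C(O)CC#CC | intermediate
7 | (2Z,6E)-8-hydroxy-3,7-dimethyldodeca-2,6-dien-10-ynal (racemic) | O=C/C=C(/C)CC/C=C(\C)C(O)CC#CC | intermediate
8 | (1R,6R)-3-methyl-6-(3-oxohept-5-yn-2-yl)cyclohex-2-en-1-ol (both epimers at the side-chain CH–CH3) | CC1=C[C@H](O)[C@H](CC1)C(C)C(=O)CC#CC | intermediate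
9 | (1S,4E,4aS,8aS)-4-(1-bromoethylidene)-1,6-dimethyl-3,4,4a,7,8,8a-hexahydronaphthalen-2(1H)-one (C10 epimer of 10) | C1C[C@@H]2[C@H](C)C(=O)C/C(=C(/C)Br)[C@@H]2C=C1C | intermediate
10 | (1R,4E,4aS,8aS)-4-(1-bromoethylidene)-1,6-dimethyl-3,4,4a,7,8,8a-hexahydronaphthalen-2(1H)-one | C1C[C@@H]2[C@@H](C)C(=O)C/C(=C(/C)Br)[C@@H]2C=C1C | intermediate
11 | (1R,4E,4aS,8aS)-4-(1-bromoethylidene)-7-hydroxy-1,6-dimethyl-3,4,4a,7,8,8a-hexahydronaphthalen-2(1H)-one (C7 epimers) | OC1C[C@@H]2[C@@H](C)C(=O)C/C(=C(/C)Br)[C@@H]2C=C1C | intermediate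
12 | (1R,4E,4aS,8aS)-4-(1-bromoethylidene)-1,6-dimethyl-3,4,4a,8a-tetrahydronaphthalene-2,7(1H,8H)-dione | O=C1C[C@@H]2[C@@H](C)C(=O)C/C(=C(/C)Br)[C@@H]2C=C1C | intermediate
13 | (1R,2R,4E,4aS,7R,8aS)-4-(1-bromoethylidene)-1,6-dimethyl-1,2,3,4,4a,7,8,8a-octahydronaphthalene-2,7-diol | O[C@@H]1C[C@@H]2[C@@H](C)[C@H](O)C/C(=C(/C)Br)[C@@H]2C=C1C | intermediate
14 | (1R,2R,4E,4aS,7R,8aS)-4-(1-hydroxypropan-2-ylidene)-1,6-dimethyl-1,2,3,4,4a,7,8,8a-octahydronaphthalene-2,7-diol | O[C@@H]1C[C@@H]2[C@@H](C)[C@H](O)C/C(=C(/C)CO)[C@@H]2C=C1C | intermediate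
15 | (1R,2R,4E,4aS,7R,8aS)-4-[1-(formyloxy)propan-2-ylidene]-1,6-dimethyl-1,2,3,4,4a,7,8,8a-octahydronaphthalene-2,7-diol | O[C@@H]1C[C@@H]2[C@@H](C)[C@H](O)C/C(=C(/C)COC=O)[C@@H]2C=C1C | intermediate
16 | (1R,2R,4E,4aS,7R,8aS)-4-[1-(formyloxy)propan-2-ylidene]-1,6-dimethyl-1,2,3,4,4a,7,8,8a-octahydronaphthalene-2,7-diyl diacetate; cadinane numbering (1S,3R,6S,9R,10R,7(11)E) | CC(=O)O[C@@H]1C[C@@H]2[C@@H](C)[C@H](OC(C)=O)C/C(=C(/C)COC=O)[C@@H]2C=C1C | target

**Totals**
Total step count: 9 (step 5 run as one pot). Longest linear sequence: 9 steps from 1.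

**Three steps most likely to fail, with fallbacks**

Step 5 (enantioselectivity of the ene reaction on an elaborated neral, and the cation–alkyne closure in the same pot). The fallback sets out from 7 and comes back at 10. An achiral Lewis acid (Me2AlCl, CH2Cl2, −78 °C) gives the racemic trans hydroxy ketone, that is 8 together with its enantiomer (1S,6S)-3-methyl-6-(3-oxohept-5-yn-2-yl)cyclohex-2-en-1-ol F1. Esterification of the racemate with (2S)-2-methoxy-2-phenylacetic acid (DCC, DMAP) gives two diastereomers, the mandelate ester of 8 F2 and the mandelate ester of ent-8 F3, which are separated by chromatography. F2 is then treated with SnBr4 and the Et3N/MeOH quench as in step 5; the allylic ester ionises at least as readily as the alcohol and gives 10.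

Step 6 (regiochemistry and yield of the SeO2 oxidation next to a ketone). The fallback sets out from 10 and comes back at 13; it removes the ketone first and sets C3 by inversion instead of by reduction. NaBH4 reduces 10 from the convex face to the equatorial 9-alcohol F4, and Ac2O/pyridine gives the 9-acetate F5. SeO2/t-BuOOH then hydroxylates C3 from the convex face to give the 3-epi allylic alcohol F6. Mitsunobu reaction with acetic acid (PPh3, DIAD) inverts C3 and gives the bromo diacetate F7, and K2CO3/MeOH returns diol 13.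

Step 8 (Stille coupling at a tetrasubstituted alkenyl bromide). The fallback sets out from 13 and comes back at 14 without a new isolated compound. Both hydroxyls are deprotonated and the bromide exchanged with t-BuLi (4.2 eq, THF, −78 °C); the configurationally stable alkenyllithium is trapped with monomeric formaldehyde to give 14 with retention of geometry.

**Further compounds**
F1 | step 5 | (1S,6S)-3-methyl-6-(3-oxohept-5-yn-2-yl)cyclohex-2-en-1-ol | CC1=C[C@@H](O)[C@@H](CC1)C(C)C(=O)CC#CC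
F2 | step 5 | (1R,6R)-3-methyl-6-(3-oxohept-5-yn-2-yl)cyclohex-2-en-1-yl (2S)-2-methoxy-2-phenylacetate | CC1=C[C@H](OC(=O)[C@@H](OC)c2ccccc2)[C@H](CC1)C(C)C(=O)CC#CC
F3 | step 5 | (1S,6S)-3-methyl-6-(3-oxohept-5-yn-2-yl)cyclohex-2-en-1-yl (2S)-2-methoxy-2-phenylacetate | CC1=C[C@@H](OC(=O)[C@@H](OC)c2ccccc2)[C@@H](CC1)C(C)C(=O)CC#CC
F4 | step 6 | (1R,2R,4E,4aS,8aS)-4-(1-bromoethylidene)-1,6-dimethyl-1,2,3,4,4a,7,8,8a-octahydronaphthalen-2-ol | C1C[C@@H]2[C@@H](C)[C@H](O)C/C(=C(/C)Br)[C@@H]2C=C1C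
F5 | step 6 | (1R,2R,4E,4aS,8aS)-4-(1-bromoethylidene)-1,6-dimethyl-1,2,3,4,4a,7,8,8a-octahydronaphthalen-2-yl acetate | C1C[C@@H]2[C@@H](C)[C@H](OC(C)=O)C/C(=C(/C)Br)[C@@H]2C=C1C
F6 | step 6 | (1R,2R,4E,4aS,7S,8aS)-4-(1-bromoethylidene)-7-hydroxy-1,6-dimethyl-1,2,3,4,4a,7,8,8a-octahydronaphthalen-2-yl acetate | O[C@H]1C[C@@H]2[C@@H](C)[C@H](OC(C)=O)C/C(=C(/C)Br)[C@@H]2C=C1C
F7 | step 6 | (1R,2R,4E,4aS,7R,8aS)-4-(1-bromoethylidene)-1,6-dimethyl-1,2,3,4,4a,7,8,8a-octahydronaphthalene-2,7-diyl diacetate | CC(=O)O[C@@H]1C[C@@H]2[C@@H](C)[C@H](OC(C)=O)C/C(=C(/C)Br)[C@@H]2C=C1C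
F0 | step 8 | none | none
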